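The earlier runs and the new flask are calculated for an exercise; noise was put on by code.

Early in the summer run the missing material, set against target, reads higher than at the last reading, and it is a small difference of scattered readings, so the reading to watch while repeating these flasks is the plateau of target.

| setting | summer | midnight | dusk | noon | ash | cedar | elm | alder | larch | birch |
|---|---|---|---|---|---|---|---|---|---|---|
| starting material | 0.055 M | 0.12 M | 0.27 M | 0.10 M | 0.10 M | 0.10 M | 0.10 M | 0.30 M | 0.060 M | 0.060 M |
| coupling partner | 1.2 equiv | 1.2 equiv | 1.2 equiv | 1.2 equiv | 1.20 equiv | 1.20 equiv | 1.20 equiv | 1.20 equiv | 1.20 equiv | 1.20 equiv |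
| protic impurity | 0.10 M | 0.10 M | 0.10 M | 0.10 M | 0.100 M | 0.400 M | 0.100 M | 0.300 M | 0.100 M | 0.100 M |
| free catalyst | 0.1 mol% | 0.1 mol% | 0.1 mol% | 0.16 mol% | 0.4 mol% | 0.1 mol% | 0.1 mol% | 0.15 mol% | 0.2 mol% | 0.1 mol% |
| temperature | 92 °C | 109 °C | 92 °C | 109 °C | 100 °C | 115 °C | 100 °C | 100 °C | 100 °C | 85 °C |
| remark | run made earlier | run made earlier | run made earlier | run made earlier |  |  |  |  |  |  |
| time |  |  |  |  | 1.5 h | 1.5 h | 1.5 h | 1.5 h | 1.5 h | 1.5 h |

| run | time / min | target / % | starting material / % |
|---|---|---|---|
| summer | 8.00 | 19 | 72 |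
| summer | 25.0 | 49 | 33 |
| summer | 40.0 | 65 | 16 |
| summer | 60.0 | 76 | 3 |
| summer | 90.0 | 81 | 0 |
| midnight | 5.00 | 42 | 41 |
| midnight | 15.0 | 77 | 5 |
| midnight | 25.0 | 81 | 0 |
| midnight | 40.0 | 83 | 1 |
| midnight | 60.0 | 81 | 0 |
| dusk | 8.00 | 68 | 27 |
| dusk | 25.0 | 96 | 0 |
| dusk | 40.0 | 94 | 0 |
| dusk | 60.0 | 95 | 2 |
| dusk | 90.0 | 97 | 2 |
| noon | 12.0 | 83 | 4 |
| noon | 25.0 | 89 | 1 |
| noon | 30.0 | 84 | 0 |
| noon | 50.0 | 85 | 2 |
| noon | 60.0 | 89 | 0 |

(standard deviation of a reading: 2 percentage points)

- steps that have been proposed: starting material + free catalyst -> catalyst intermediate A; coupling partner + catalyst intermediate A <-> catalyst intermediate B; catalyst intermediate B -> free catalyst + target; starting material + protic impurity -> quenched substrate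
- no earlier run changes the charge of protic impurity; that part of a forecast is a guess

1. the flasks put in order of amount of target, in percent of the starting material charged, best first, at 1.5 h (ash / cedar / elm / alder / larch / birch)
2. the amount of target, in percent of the starting material charged of the flask you put first, at 1.5 h
3. the amount of target, in percent of the starting material charged of the flask you put last, at 1.5 h

Two of the proposed steps consume starting material: capture by free catalyst, on the route to target, and quenching by protic impurity. We define ρ as quenched substrate over target, counting as quenched whatever is found as neither target nor starting material. The catalyst charge of 0.1 mol% is too small to matter in this balance.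

The first way to ρ uses an early reading. In the summer run it gives 0.474 at 8.00 min, then 0.367 at 25.0 min.

The second way uses the final plateau, and the summer run's last reading gives 0.235. The early figure is larger, and the midnight run parts the same way, 0.405 against 0.224. So the early ratio cheats: it is a snapshot that drifts downward as the run proceeds, and it rests on a difference of a few points with a scatter of 2 percentage points. The plateau is what is asked, so we trust it.

Next we test the plateau against G, impurity concentration over catalyst concentration. At 92 °C, summer has G = 1820, and ρ/G is 1.29 × 10⁻⁴. Dusk has G = 370, and its plateau gives 1.27 × 10⁻⁴, which is close. At 109 °C, midnight gives 2.69 × 10⁻⁴ and noon 2.44 × 10⁻⁴.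

Taking geometric means gives 1.28 × 10⁻⁴ and 2.57 × 10⁻⁴. Since 100 °C lies near the middle of these temperatures, their geometric mean gives 1.81 × 10⁻⁴, our quench constant a, ρ over G at one temperature. Target is then 1/(1 + aG), assuming quenching is first order in impurity, which is a guess.

At 100 °C, G is 250 for ash, 667 for alder, 833 for larch and 1000 for elm, so we rank them in that order. Our reckoning gives ash 95.7%. Extrapolating a to 115 °C gives cedar 43.6%.

The forecast, made separately from its own rough fits, says ash > alder > larch > elm > birch > cedar, with 95% at the top and 44% at the bottom. Its ground for the low end is “Heat therefore favours quenching”.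

The flasks give ash > alder > larch > elm > birch > cedar, with 94.5% at the top and 46.4% at the bottom, so the forecast held.

    starting material + free catalyst → catalyst intermediate A (k = 2070 M⁻¹ min⁻¹, Ea = 50.0 kJ mol⁻¹)
    coupling partner + catalyst intermediate A ⇌ catalyst intermediate B (K = 5.10 M⁻¹, k = 931 M⁻¹ min⁻¹, Ea = 46.0 kJ mol⁻¹, ΔH = −21.0 kJ mol⁻¹)
    catalyst intermediate B → free catalyst + target (k = 4410 min⁻¹, Ea = 63.0 kJ mol⁻¹)
    starting material + protic impurity → quenched substrate (k = 0.203 M⁻¹ min⁻¹, Ea = 84.0 kJ mol⁻¹)
    (constants at 100 °C)

The shortfall in ash comes from quenching: without that step ash gives 100% instead of 94.5%. From its own yield, ash has ρ = 0.0579, so a reads 2.32 × 10⁻⁴, above our 1.81 × 10⁻⁴. Carried to alder, with its different charges, this value predicts 86.6%, and alder gives 87.2%.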